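Numbering follows the target SMILES with carbonyl oxygens and the two methyl branches left out: C1–C4, O5, C6–C15, O16, N17, C18–C23 (lactone A: C4, O5, C6, C7, C8; lactone B: C12–C15, O16; ketone C9; lactam carbonyl C23).
Enabling feature: in the nine-membered ring C3–C4–C8–C9–C10–C11–N17–C23–C22 the lactam carbon C23 and the ketone C9 both sit next to C8 and are linked on the other side by N17–C11–C10, so a C23–C8 bond would fold this ring into a cyclopentanone (C23, C22, C3, C4, C8) whose 2-acyl chain ends in N17.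
Cuts, last-formed bond first: N17–C18 (reductive amidoalkylation), O5–C6 and O16–C15 (lactones), N17–C23 with C8–C23 restored (ring expansion), C8–C7, C8–C9, then C3–C2 and C22–C21 on the ring and C12–C13, C13–C14 in the side chain.
Forward: the cyclopentanone is built first, C8 is acylated (aldol, oxidation) and alkylated to a quaternary centre, the nine-membered lactam arises by ring expansion, both lactones then close, and the azepane ring closes last.
Stereochemistry: C4 comes from (R)-4-silyloxycyclopentenone and steers C3 and C22 (all-trans); C11 comes from O-benzyl-L-homoserine and C12 from Felkin–Anh reduction next to NBn2; C14 and C7 come from SN2 inversion of (S)-lactate triflates; C8 is set by equilibration through the C9 enol when lactone A closes.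

Key step: step 17

Assumption: C8 is α to the C9 ketone and therefore labile after step 17; the natural arrangement (lactone A cis-fused to the nine-membered ring, C9 anti to the C7 methyl group) is taken to be the thermodynamically preferred one once C4 and C7 are fixed.

Step 1
Reactants: 1 (R)-4-[(tert-butyldimethylsilyl)oxy]cyclopent-2-en-1-one
Product: 2 (R)-4-[(tert-butyldimethylsilyl)oxy]-2-iodocyclopent-2-en-1-one
Conditions: I2, pyridine/CH2Cl2, 0 °C to rt
Reagents that add atoms: iodine, II
Why: α-iodination of an enone by pyridine-mediated addition, iodination and elimination (Johnson iodination) should leave C4 untouched.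

Step 2
Reactants: 2 (R)-4-[(tert-butyldimethylsilyl)oxy]-2-iodocyclopent-2-en-1-one; 3 4,4-diethoxybut-1-ene
Product: 5 (R)-4-[(tert-butyldimethylsilyl)oxy]-2-(4,4-diethoxybutyl)cyclopent-2-en-1-one, via B-(4,4-diethoxybutyl)-9-BBN 4 (not isolated)
Conditions: 3, 9-BBN, THF, 0 °C to rt; then 2, PdCl2(dppf) (5 mol %), AsPh3, Cs2CO3, DMF/THF/H2O, rt
Reagents that add atoms: none
Why: anti-Markovnikov hydroboration followed by B-alkyl Suzuki–Miyaura coupling with an α-iodoenone is the established way to attach a saturated chain (C21–C18) to C22 of a 4-silyloxycyclopentenone.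

Step 3
Reactants: 5 (R)-4-[(tert-butyldimethylsilyl)oxy]-2-(4,4-diethoxybutyl)cyclopent-2-en-1-one
Product: 6 (2R,3R,4R)-4-[(tert-butyldimethylsilyl)oxy]-2-(4,4-diethoxybutyl)-3-ethylcyclopentan-1-one (all-trans)
Conditions: EtMgBr, CuBr·SMe2 (20 mol %), THF, −78 to −40 °C; sat. aq. NH4Cl
Reagents that add atoms: ethylmagnesium bromide, CC[Mg]Br
Why: copper-catalysed conjugate addition should deliver ethyl to C3 anti to the C4 silyloxy group, and protonation of the enolate should give the more stable 2,3-trans ketone, so C3 and C22 are both set from C4 as in the two-component prostaglandin coupling.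

Step 4
Reactants: 7 O-benzyl-L-homoserine
Product: 8 benzyl (S)-4-(benzyloxy)-2-(dibenzylamino)butanoate
Conditions: BnBr (3.3 equiv), K2CO3, EtOH/H2O, reflux
Reagents that add atoms: benzyl bromide, BrCc1ccccc1
Why: exhaustive N,N-dibenzylation with concurrent benzyl ester formation is the standard entry to configurationally robust N,N-dibenzylamino esters.

Step 5
Reactants: 8 benzyl (S)-4-(benzyloxy)-2-(dibenzylamino)butanoate
Product: 9 allyl (S)-6-(benzyloxy)-4-(dibenzylamino)-3-oxohexanoate
Conditions: allyl acetate (2.5 equiv), LiN(iPr)2 (2.5 equiv), THF, −78 °C; AcOH quench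
Reagents that add atoms: allyl acetate, CC(=O)OCC=C
Why: crossed Claisen condensation of an acetate lithium enolate with an N,N-dibenzylamino ester is known to give the β-keto ester without racemisation at the α-carbon (C11), and it brings in C13.

Step 6
Reactants: 10 tert-butyl (S)-lactate
Product: 11 tert-butyl (S)-2-{[(trifluoromethyl)sulfonyl]oxy}propanoate
Conditions: Tf2O, 2,6-lutidine, CH2Cl2, −78 to 0 °C; used directly
Reagents that add atoms: trifluoromethanesulfonic anhydride, FC(F)(F)S(=O)(=O)OS(=O)(=O)C(F)(F)F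
Why: O-sulfonylation of the α-hydroxy ester occurs at oxygen and so retains the configuration of the stereocentre.

Step 7
Reactants: 9 allyl (S)-6-(benzyloxy)-4-(dibenzylamino)-3-oxohexanoate; 11 tert-butyl (S)-2-{[(trifluoromethyl)sulfonyl]oxy}propanoate
Product: 13 1-allyl 4-tert-butyl (3S)-2-[(S)-4-(benzyloxy)-2-(dibenzylamino)butanoyl]-3-methylbutanedioate (C13 epimers), via sodium enolate 12 (not isolated)
Conditions: NaH (1.0 equiv), THF, 0 °C; then 11, 0 °C to rt
Reagents that add atoms: none
Why: C-alkylation of a β-keto ester enolate with a 2-triflyloxy ester is a clean SN2 reaction with inversion, so the (S)-lactate sets C14 as required (the descriptor stays S because the priorities change).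

Step 8
Reactants: 13 1-allyl 4-tert-butyl (3S)-2-[(S)-4-(benzyloxy)-2-(dibenzylamino)butanoyl]-3-methylbutanedioate
Product: 15 tert-butyl (2S,5S)-7-(benzyloxy)-5-(dibenzylamino)-2-methyl-4-oxoheptanoate, via β-keto acid 14 (not isolated)
Conditions: Pd(PPh3)4 (5 mol %), morpholine, THF, rt
Reagents that add atoms: none
Why: Tsuji deallylation through a π-allyl palladium complex and spontaneous decarboxylation of the β-keto acid should remove the activating ester under near-neutral conditions that spare the tert-butyl ester, the benzyl groups, C11 and C14.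

Step 9
Reactants: 15 tert-butyl (2S,5S)-7-(benzyloxy)-5-(dibenzylamino)-2-methyl-4-oxoheptanoate
Product: 16 tert-butyl (2S,4S,5S)-7-(benzyloxy)-5-(dibenzylamino)-4-hydroxy-2-methylheptanoate
Conditions: NaBH4, MeOH, −20 °C
Reagents that add atoms: none
Why: Felkin–Anh (non-chelation) reduction of an α-(dibenzylamino) ketone, with hydride entering anti to the bulky NBn2 group, should give the syn (11S,12S) amino alcohol, as in the statine series.

Step 10
Reactants: 16 tert-butyl (2S,4S,5S)-7-(benzyloxy)-5-(dibenzylamino)-4-hydroxy-2-methylheptanoate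
Product: 17 tert-butyl (2S,4S,5S)-7-(benzyloxy)-4-[(tert-butyldimethylsilyl)oxy]-5-(dibenzylamino)-2-methylheptanoate
Conditions: TBSOTf (1.2 equiv), 2,6-lutidine, CH2Cl2, −78 to 0 °C
Reagents that add atoms: tert-butyldimethylsilyl triflate, CC(C)(C)[Si](C)(C)OS(=O)(=O)C(F)(F)F
Why: the silyl triflate should silylate the hindered C12 hydroxyl at low temperature before the tert-butyl ester is affected, masking lactone B as a silyl ether ester.

Step 11
Reactants: 17 tert-butyl (2S,4S,5S)-7-(benzyloxy)-4-[(tert-butyldimethylsilyl)oxy]-5-(dibenzylamino)-2-methylheptanoate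
Product: 18 tert-butyl (2S,4S,5S)-5-amino-4-[(tert-butyldimethylsilyl)oxy]-7-hydroxy-2-methylheptanoate
Conditions: H2 (1 atm), Pd(OH)2/C, MeOH, rt
Reagents that add atoms: none
Why: hydrogenolysis should remove both N-benzyl groups and the O-benzyl ether in one operation, and the tert-butyl ester resists attack by the freed amine.

Step 12
Reactants: 18 tert-butyl (2S,4S,5S)-5-amino-4-[(tert-butyldimethylsilyl)oxy]-7-hydroxy-2-methylheptanoate
Product: 19 tert-butyl (2S,4S,5S)-5-azido-4-[(tert-butyldimethylsilyl)oxy]-7-hydroxy-2-methylheptanoate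
Conditions: imidazole-1-sulfonyl azide hydrogen sulfate, CuSO4·5H2O (cat.), K2CO3, MeOH, rt
Reagents that add atoms: imidazole-1-sulfonyl azide hydrogen sulfate, [N-]=[N+]=NS(=O)(=O)n1ccnc1.OS(=O)(=O)O
Why: copper-catalysed diazo transfer converts a primary amine into the azide without breaking the C11–N bond, so C11 keeps its configuration.

Step 13
Reactants: 19 tert-butyl (2S,4S,5S)-5-azido-4-[(tert-butyldimethylsilyl)oxy]-7-hydroxy-2-methylheptanoate
Product: 20 tert-butyl (2S,4S,5S)-5-azido-4-[(tert-butyldimethylsilyl)oxy]-2-methyl-7-oxoheptanoate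
Conditions: Dess–Martin periodinane, NaHCO3, CH2Cl2, 0 °C to rt; used crude
Reagents that add atoms: none
Why: buffered Dess–Martin oxidation gives the C9 aldehyde under neutral conditions that should avoid β-elimination of the C11 azide.

Step 14
Reactants: 6 (2R,3R,4R)-4-[(tert-butyldimethylsilyl)oxy]-2-(4,4-diethoxybutyl)-3-ethylcyclopentan-1-one; 20 tert-butyl (2S,4S,5S)-5-azido-4-[(tert-butyldimethylsilyl)oxy]-2-methyl-7-oxoheptanoate
Product: 22 β-hydroxy ketone with the new C8–C9 bond (3R,4S,11S,12S,14S,22R; C8 and C9 epimers), via lithium enolate 21 (not isolated)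
Conditions: 6, LiN(iPr)2 (1.05 equiv), THF, −78 °C; then 20, −78 °C; AcOH quench at −78 °C
Reagents that add atoms: none
Why: kinetic deprotonation should occur at the C8 methylene and not at the tertiary C22, the β-silyloxy lithium enolate is stable at −78 °C, and aldol addition to the aldehyde is fast; the C8 and C9 configurations are erased later.

Step 15
Reactants: 22 β-hydroxy ketone with the new C8–C9 bond
Product: 23 2-acylcyclopentanone (1,3-diketone C9/C23; 3R,4S,11S,12S,14S,22R)
Conditions: Dess–Martin periodinane, NaHCO3, CH2Cl2, rt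
Reagents that add atoms: none
Why: Dess–Martin oxidation is the standard conversion of a β-hydroxy ketone into a 1,3-diketone and is compatible with the azide, the acetal and the silyl ethers.

Step 16
Reactants: 23 2-acylcyclopentanone (1,3-diketone C9/C23); 24 ethyl (S)-2-{[(trifluoromethyl)sulfonyl]oxy}propanoate (commercial)
Product: 26 azido 2-acyl-2-alkylcyclopentanone (C8 quaternary; 3R,4S,7S,11S,12S,14S,22R; either C8 epimer), via sodium enolate 25 (not isolated)
Conditions: NaH (1.0 equiv), THF, 0 °C; then 24, −20 °C to rt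
Reagents that add atoms: none
Why: the chelated sodium enolate of a 1,3-dicarbonyl should be C-alkylated by the 2-triflyloxy ester in an SN2 reaction with inversion, which makes C8 quaternary and sets C7 (S) by reagent control, while one equivalent of base leaves the β-azido ketone and the β-silyloxy group undisturbed.

Step 17
Reactants: 26 azido 2-acyl-2-alkylcyclopentanone
Product: 29 nine-membered keto-lactam (free N17–H; 3R,4S,7S,11S,12S,14S,22R; C8 epimers), via amino diketone 27 (not isolated), via bicyclic hemiaminal 28 (not isolated)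
Conditions: H2 (1 atm), 10% Pd/C, EtOAc, rt; filter; then Et3N (2 equiv), EtOAc, rt to 45 °C
Reagents that add atoms: none
Why: Hydrogenolysis of the C11 azide gives amine 27, whose nitrogen N17 adds to the cyclopentanone carbonyl C23 (6-exo-trig, ring N17–C11–C10–C9–C8–C23) to give hemiaminal 28; collapse of its alkoxide breaks C23–C8 and expels C8 as the enolate of the C9 ketone, so after protonation the nine-membered lactam has arisen by four-atom ring expansion and not by end-to-end closure. The closest known reaction type is the amine-triggered acyl-transfer (retro-Claisen) ring expansion of cyclic β-keto esters and other 2-acyl-2-substituted cycloalkanones, including variants triggered by hydrogenolytic unmasking of the nitrogen. No stereocentre is set under control here: C8 becomes an epimerisable CH that is fixed in step 18, and C3, C4, C7, C11, C12, C14 and C22 are spectators. The step needs chemoselectivity among five carbonyl groups: only C23 gives a six-membered adduct with N17, C9 would need a four-membered ring, the C6 ethyl ester a seven-membered one, and C15 is shielded as a tert-butyl ester with O16 silylated. Because C8 is quaternary the diketone cannot divert to an enaminone, and amide formation together with release of cyclopentanone strain should drive the fragmentation. The catalyst is removed before the base is added so that any cyclic imine formed by dehydration of 28 is not hydrogenated but can rehydrate and fragment.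

Step 18
Reactants: 29 nine-membered keto-lactam
Product: 30 bis-lactone keto-lactam aldehyde (3R,4S,7S,8S,11S,12S,14S,22R; C18 aldehyde)
Conditions: TFA/H2O (9:1), 0 °C to rt; evaporation from toluene
Reagents that add atoms: water, O
Why: aqueous acid should cleave both silyl ethers, the tert-butyl ester and the acetal, after which O16 and O5 lactonise onto C15 and C6 (5-exo-trig each), while C8 equilibrates through the C9 enol to the cis-fused lactone with C9 anti to the fixed C7 methyl group.

Step 19
Reactants: 30 bis-lactone keto-lactam aldehyde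
Product: 33 target CNP0311700.2, via cyclic N-acyl hemiaminal 31 (not isolated), via N-acyliminium ion 32 (not isolated)
Conditions: Et3SiH (5 equiv), TFA/CH2Cl2 (1:4), 0 °C to rt
Reagents that add atoms: none
Why: reductive amidoalkylation: the lactam N17–H adds to the C18 aldehyde (7-exo-trig), acid ionises the hemiaminal, and excess silane reduces the N-acyliminium ion faster than it reduces the C9 ketone, closing the azepane ring without creating a stereocentre.

Compound list
1 | (R)-4-[(tert-butyldimethylsilyl)oxy]cyclopent-2-en-1-one | O=C1C=C[C@H](O[Si](C)(C)C(C)(C)C)C1 | starting material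
2 | (R)-4-[(tert-butyldimethylsilyl)oxy]-2-iodocyclopent-2-en-1-one | O=C1C(I)=C[C@H](O[Si](C)(C)C(C)(C)C)C1 | intermediate
3 | 4,4-diethoxybut-1-ene | C=CCC(OCC)OCC | starting material
4 | B-(4,4-diethoxybutyl)-9-borabicyclo[3.3.1]nonane | CCOC(CCCB1C2CCCC1CCC2)OCC | intermediate
5 | (R)-4-[(tert-butyldimethylsilyl)oxy]-2-(4,4-diethoxybutyl)cyclopent-2-en-1-one | CCOC(CCCC1=C[C@H](O[Si](C)(C)C(C)(C)C)CC1=O)OCC | intermediate
6 | (2R,3R,4R)-4-[(tert-butyldimethylsilyl)oxy]-2-(4,4-diethoxybutyl)-3-ethylcyclopentan-1-one | CC[C@H]1[C@H](O[Si](C)(C)C(C)(C)C)CC(=O)[C@@H]1CCCC(OCC)OCC | intermediate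
7 | O-benzyl-L-homoserine | N[C@@H](CCOCc1ccccc1)C(=O)O | starting material
8 | benzyl (S)-4-(benzyloxy)-2-(dibenzylamino)butanoate | O=C(OCc1ccccc1)[C@H](CCOCc1ccccc1)N(Cc1ccccc1)Cc1ccccc1 | intermediate
9 | allyl (S)-6-(benzyloxy)-4-(dibenzylamino)-3-oxohexanoate | C=CCOC(=O)CC(=O)[C@H](CCOCc1ccccc1)N(Cc1ccccc1)Cc1ccccc1 | intermediate
10 | tert-butyl (S)-lactate | C[C@H](O)C(=O)OC(C)(C)C | starting material
11 | tert-butyl (S)-2-{[(trifluoromethyl)sulfonyl]oxy}propanoate | C[C@H](OS(=O)(=O)C(F)(F)F)C(=O)OC(C)(C)C | intermediate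
12 | sodium enolate of 9 | [Na+].C=CCOC(=O)C=C([O-])[C@H](CCOCc1ccccc1)N(Cc1ccccc1)Cc1ccccc1 | intermediate
13 | 1-allyl 4-tert-butyl (3S)-2-[(S)-4-(benzyloxy)-2-(dibenzylamino)butanoyl]-3-methylbutanedioate | C=CCOC(=O)C([C@H](C)C(=O)OC(C)(C)C)C(=O)[C@H](CCOCc1ccccc1)N(Cc1ccccc1)Cc1ccccc1 | intermediate
14 | (3S)-2-[(S)-4-(benzyloxy)-2-(dibenzylamino)butanoyl]-4-(tert-butoxy)-3-methyl-4-oxobutanoic acid | OC(=O)C([C@H](C)C(=O)OC(C)(C)C)C(=O)[C@H](CCOCc1ccccc1)N(Cc1ccccc1)Cc1ccccc1 | intermediate
15 | tert-butyl (2S,5S)-7-(benzyloxy)-5-(dibenzylamino)-2-methyl-4-oxoheptanoate | CC(C)(C)OC(=O)[C@@H](C)CC(=O)[C@H](CCOCc1ccccc1)N(Cc1ccccc1)Cc1ccccc1 | intermediate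
16 | tert-butyl (2S,4S,5S)-7-(benzyloxy)-5-(dibenzylamino)-4-hydroxy-2-methylheptanoate | CC(C)(C)OC(=O)[C@@H](C)C[C@H](O)[C@H](CCOCc1ccccc1)N(Cc1ccccc1)Cc1ccccc1 | intermediate
17 | tert-butyl (2S,4S,5S)-7-(benzyloxy)-4-[(tert-butyldimethylsilyl)oxy]-5-(dibenzylamino)-2-methylheptanoate | CC(C)(C)OC(=O)[C@@H](C)C[C@H](O[Si](C)(C)C(C)(C)C)[C@H](CCOCc1ccccc1)N(Cc1ccccc1)Cc1ccccc1 | intermediate
18 | tert-butyl (2S,4S,5S)-5-amino-4-[(tert-butyldimethylsilyl)oxy]-7-hydroxy-2-methylheptanoate | CC(C)(C)OC(=O)[C@@H](C)C[C@H](O[Si](C)(C)C(C)(C)C)[C@H](CCO)N | intermediate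
19 | tert-butyl (2S,4S,5S)-5-azido-4-[(tert-butyldimethylsilyl)oxy]-7-hydroxy-2-methylheptanoate | CC(C)(C)OC(=O)[C@@H](C)C[C@H](O[Si](C)(C)C(C)(C)C)[C@H](CCO)N=[N+]=[N-] | intermediate
20 | tert-butyl (2S,4S,5S)-5-azido-4-[(tert-butyldimethylsilyl)oxy]-2-methyl-7-oxoheptanoate | CC(C)(C)OC(=O)[C@@H](C)C[C@H](O[Si](C)(C)C(C)(C)C)[C@H](CC=O)N=[N+]=[N-] | intermediate
21 | lithium enolate of 6 (C8=C23) | [Li+].CC[C@H]1[C@H](O[Si](C)(C)C(C)(C)C)C=C([O-])[C@@H]1CCCC(OCC)OCC | intermediate
22 | β-hydroxy ketone (C8–C9 aldol adduct of 6 and 20; C8 and C9 epimers) | CC[C@H]1[C@H](O[Si](C)(C)C(C)(C)C)C(C(O)C[C@@H]([C@@H](O[Si](C)(C)C(C)(C)C)C[C@H](C)C(=O)OC(C)(C)C)N=[N+]=[N-])C(=O)[C@@H]1CCCC(OCC)OCC | intermediate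
23 | 2-acylcyclopentanone (1,3-diketone C9/C23, drawn as the keto form) | CC[C@H]1[C@H](O[Si](C)(C)C(C)(C)C)C(C(=O)C[C@@H]([C@@H](O[Si](C)(C)C(C)(C)C)C[C@H](C)C(=O)OC(C)(C)C)N=[N+]=[N-])C(=O)[C@@H]1CCCC(OCC)OCC | intermediate
24 | ethyl (S)-2-{[(trifluoromethyl)sulfonyl]oxy}propanoate | C[C@H](OS(=O)(=O)C(F)(F)F)C(=O)OCC | starting material
25 | sodium enolate of 23 | [Na+].CC[C@H]1[C@H](O[Si](C)(C)C(C)(C)C)C(C(=O)C[C@@H]([C@@H](O[Si](C)(C)C(C)(C)C)C[C@H](C)C(=O)OC(C)(C)C)N=[N+]=[N-])=C([O-])[C@@H]1CCCC(OCC)OCC | intermediate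
26 | azido 2-acyl-2-alkylcyclopentanone (ring-expansion precursor; C8 quaternary, either epimer) | CC[C@H]1[C@H](O[Si](C)(C)C(C)(C)C)C([C@H](C)C(=O)OCC)(C(=O)C[C@@H]([C@@H](O[Si](C)(C)C(C)(C)C)C[C@H](C)C(=O)OC(C)(C)C)N=[N+]=[N-])C(=O)[C@@H]1CCCC(OCC)OCC | intermediate
27 | amino diketone (free N17 amine) | CC[C@H]1[C@H](O[Si](C)(C)C(C)(C)C)C([C@H](C)C(=O)OCC)(C(=O)C[C@@H]([C@@H](O[Si](C)(C)C(C)(C)C)C[C@H](C)C(=O)OC(C)(C)C)N)C(=O)[C@@H]1CCCC(OCC)OCC | intermediate
28 | bicyclic hemiaminal (N17–C23 bond, C23–OH) | CC[C@H]1[C@H](O[Si](C)(C)C(C)(C)C)C2([C@H](C)C(=O)OCC)C(=O)C[C@@H]([C@@H](O[Si](C)(C)C(C)(C)C)C[C@H](C)C(=O)OC(C)(C)C)NC2(O)[C@@H]1CCCC(OCC)OCC | intermediate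
29 | nine-membered keto-lactam (free N17–H, lactones masked; C8 epimers) | CC[C@H]1[C@H](O[Si](C)(C)C(C)(C)C)C([C@H](C)C(=O)OCC)C(=O)C[C@@H]([C@@H](O[Si](C)(C)C(C)(C)C)C[C@H](C)C(=O)OC(C)(C)C)NC(=O)[C@@H]1CCCC(OCC)OCC | intermediate
30 | bis-lactone keto-lactam aldehyde (3R,4S,7S,8S,11S,12S,14S,22R) | CC[C@H]1[C@@H]2OC(=O)[C@@H](C)[C@@H]2C(=O)C[C@@H]([C@@H]2C[C@H](C)C(=O)O2)NC(=O)[C@@H]1CCCC=O | intermediate
31 | cyclic N-acyl hemiaminal (N17–C18 bond, C18–OH) | CC[C@H]1[C@@H]2OC(=O)[C@@H](C)[C@@H]2C(=O)C[C@@H]([C@@H]2C[C@H](C)C(=O)O2)N2C(O)CCC[C@H]1C2=O | intermediate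
32 | N-acyliminium ion (N17=C18) trifluoroacetate | CC[C@H]1[C@@H]2OC(=O)[C@@H](C)[C@@H]2C(=O)C[C@@H]([C@@H]2C[C@H](C)C(=O)O2)[N+]2=CCCC[C@H]1C2=O.[O-]C(=O)C(F)(F)F | intermediate
33 | CNP0311700.2 (3R,4S,7S,8S,11S,12S,14S,22R) | CC[C@H]1[C@@H]2OC(=O)[C@@H](C)[C@@H]2C(=O)C[C@@H]([C@@H]2C[C@H](C)C(=O)O2)N2CCCC[C@H]1C2=O | target

Total step count: 19. Longest linear sequence: 15 steps (7 to 33 through steps 4, 5 and 7–19).

Steps most likely to fail

Step 17. The hemiaminal may dehydrate to a cyclic imine or enamine that is hydrogenated to a piperidine while H2 and catalyst are present, or the fragmentation may stall because the leaving group is only a ketone enolate on a congested quaternary carbon. The fallback avoids hydrogen altogether and sets out from 26. Treatment with PMe3 in dry toluene (rt to 60 °C) should give the iminophosphorane, which closes on C23 by intramolecular aza-Wittig reaction to the bicyclic imine F1; this can be isolated. Warming F1 in wet THF with catalytic AcOH and then Et3N should hydrate the C23=N17 bond to hemiaminal 28, which can be heated as needed without risk of reduction and fragments to 29, where the route is rejoined.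

Step 16. The ambident diketone enolate may be alkylated on oxygen, the triflate may undergo elimination to ethyl acrylate followed by Michael addition (a homologous chain), or substitution at the congested C8 may not proceed. The fallback builds the C8–C7 bond by conjugate addition and sets out from 23. Addition of 23 to (E)-1-nitropropene (catalytic Et3N or a bifunctional thiourea catalyst, toluene, rt) should give the nitro compound F2 with C8 quaternary. Oxidation of the primary nitro group with NaNO2/AcOH in DMSO (35 °C) should give the carboxylic acid F3, and EtI/KHCO3 in DMF should give the ethyl ester. The route is rejoined at 26, obtained together with its C7 epimer, so C7 then also depends on equilibration next to C8 once lactone A is closed.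

Step 18. In strong acid the free β-hydroxy ketone (C4–OH, C8–H, C9=O) may lose the C4 oxygen by elimination before lactone A closes, and the equilibration at C8 may be incomplete. The fallback unmasks in two stages and sets out from 29. HF·pyridine buffered with pyridine in THF (0 °C to rt) should remove both silyl ethers and let O5 close lactone A under mild conditions, giving the hydroxy lactone F4 with the tert-butyl ester and the acetal intact. C8 can then be equilibrated on this lactone with Et3N in CH2Cl2, where elimination of the lactone oxygen is stereoelectronically disfavoured, and brief TFA/H2O treatment closes lactone B and frees the aldehyde, rejoining the route at 30.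

Further compounds
F1 | step 17 | bicyclic imine (C23=N17) from intramolecular aza-Wittig reaction of 26 | CC[C@H]1[C@H](O[Si](C)(C)C(C)(C)C)C2([C@H](C)C(=O)OCC)C(=O)C[C@@H]([C@@H](O[Si](C)(C)C(C)(C)C)C[C@H](C)C(=O)OC(C)(C)C)N=C2[C@@H]1CCCC(OCC)OCC
F2 | step 16 | Michael adduct of 23 with 1-nitropropene (C8 quaternary, C7 bearing CH3 and CH2NO2; epimers) | CC[C@H]1[C@H](O[Si](C)(C)C(C)(C)C)C(C(C)C[N+](=O)[O-])(C(=O)C[C@@H]([C@@H](O[Si](C)(C)C(C)(C)C)C[C@H](C)C(=O)OC(C)(C)C)N=[N+]=[N-])C(=O)[C@@H]1CCCC(OCC)OCC
F3 | step 16 | C6 carboxylic acid corresponding to 26 (C7 epimers) | CC[C@H]1[C@H](O[Si](C)(C)C(C)(C)C)C(C(C)C(=O)O)(C(=O)C[C@@H]([C@@H](O[Si](C)(C)C(C)(C)C)C[C@H](C)C(=O)OC(C)(C)C)N=[N+]=[N-])C(=O)[C@@H]1CCCC(OCC)OCC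
F4 | step 18 | keto-lactam with lactone A closed, C12–OH free, tert-butyl ester and diethyl acetal intact | CC[C@H]1[C@@H]2OC(=O)[C@@H](C)[C@@H]2C(=O)C[C@@H]([C@@H](O)C[C@H](C)C(=O)OC(C)(C)C)NC(=O)[C@@H]1CCCC(OCC)OCC
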